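**Assumption:** the target has no stereocentre (it is achiral), so no enantiocontrol is needed; the only stereo-element on the route is the alkene geometry of 8, which is lost in the last step.

## Retrosynthetic overview

1. Target ⇐ hydride reduction of a 2-bromoindol-3-ylmethylene iminium ⇐ POBr3 bromodeoxygenation/aromatisation of a push–pull enaminone, 3-(dimethylaminomethylidene)oxindole.
2. Key C–C disconnection: the exocyclic C3–CH bond. The C3 ketone carbon of an isatin is turned into a carbanion by P(NMe2)3 (Kukhtin–Ramirez umpolung) and joined to the iminium carbon of Eschenmoser's salt; loss of HMPA then gives the C=C.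
3. 5,6-Dibromo-1-methylisatin ⇐ C5 bromination ⇐ N-methylation ⇐ 6-bromoisatin.
4. No ring is built: the benzene ring and the five-membered ring are bought fused in the isatin, and the five-membered ring is only aromatised in the last step.

## Route

**Step 1**
Reactants: 1 6-bromoisatin (6-bromo-1H-indole-2,3-dione)
Product: 2 6-bromo-1-methylisatin (6-bromo-1-methylindoline-2,3-dione)
Conditions: MeI (1.2 equiv), K2CO3 (1.5 equiv), DMF, 0 °C to rt
Reagents that add atoms: iodomethane, CI
Why: The acidic isatin N–H is deprotonated by K2CO3 and the amide anion is N-alkylated by MeI (SN2); methylating first also shields C7 for the next step.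

**Step 2**
Reactants: 2 6-bromo-1-methylisatin
Product: 3 5,6-dibromo-1-methylisatin (5,6-dibromo-1-methylindoline-2,3-dione)
Conditions: NBS (1.05 equiv), conc. H2SO4, 0 °C to rt
Reagents that add atoms: N-bromosuccinimide, O=C1CCC(=O)N1Br
Why: Electrophilic aromatic bromination goes to C5, which is para to the amide nitrogen, ortho to the C6 bromine and meta to the C3 ketone, whereas C7 is wedged between N–Me and Br and C4 lies next to the ketone.

**Step 3**
Reactants: 3 5,6-dibromo-1-methylisatin; 4 tris(dimethylamino)phosphine; 5 Eschenmoser's salt (N,N-dimethylmethyleneiminium iodide)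
Product: 8 (E)-5,6-dibromo-3-[(dimethylamino)methylidene]-1-methylindolin-2-one, via oxyphosphonium enolate 6 (not isolated), via alkoxyphosphonium iodide 7 (not isolated)
Conditions: P(NMe2)3 (1.05 equiv, slow addition), CH2Cl2, −78 °C; then CH2=NMe2+ I− (1.2 equiv), MeCN, −78 to 0 °C; then DBU (2 equiv), 0 °C to rt
Reagents that add atoms: none
Why: Proposed new method: trivalent phosphorus attacks the C3 carbonyl oxygen of the 1,2-dicarbonyl (Kukhtin–Ramirez addition), so the normally electrophilic ketone carbon becomes the carbon nucleophile of a 2-oxidoindole and adds Mannich-fashion to the iminium carbon (also normally electrophilic) to give 7; DBU then removes a CH2N proton with expulsion of HMPA, either by direct E2 or through the spiro-aziridinium ion formed by the neighbouring amine, both ending at the same conjugated enaminone and driven by P=O formation; the closest known reaction types are P(NMe2)3-mediated umpolung C-alkylation/olefination of 1,2-dicarbonyl compounds with benzylic bromides and reductive aziridination of isatins with imines; 7 is racemic and transient, and the E/Z ratio of 8 does not matter.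

**Step 4**
Reactants: 8 (E)-5,6-dibromo-3-[(dimethylamino)methylidene]-1-methylindolin-2-one
Product: 10 2,5,6-tribromo-1-methylgramine, via iminium dibromophosphate 9 (not isolated)
Conditions: POBr3 (1.2 equiv), ClCH2CH2Cl, 60 °C; then NaBH4 (3 equiv), EtOH, 0 °C; aq. NaOH work-up
Reagents that add atoms: phosphorus oxybromide, O=P(Br)(Br)Br
Why: POBr3 O-phosphorylates the vinylogous amide and bromide replaces the phosphate at C2 by addition–elimination, giving the aromatic 2-bromoindole iminium that is also the intermediate of the Vilsmeier–Haack–Arnold bromoformylation of oxindoles; NaBH4 then delivers hydride to the exocyclic iminium carbon, as in the reductive work-up of Vilsmeier salts to ArCH2NMe2.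

## Compound list

1 | 6-bromoisatin (6-bromo-1H-indole-2,3-dione) | O=C1Nc2cc(Br)ccc2C1=O | starting material
2 | 6-bromo-1-methylisatin | CN1C(=O)C(=O)c2ccc(Br)cc21 | intermediate
3 | 5,6-dibromo-1-methylisatin | CN1C(=O)C(=O)c2cc(Br)c(Br)cc21 | intermediate
4 | tris(dimethylamino)phosphine | CN(C)P(N(C)C)N(C)C | starting material
5 | Eschenmoser's salt (N,N-dimethylmethyleneiminium iodide) | C=[N+](C)C.[I-] | starting material
6 | 5,6-dibromo-1-methyl-3-{[tris(dimethylamino)phosphonio]oxy}-1H-indol-2-olate (Kukhtin–Ramirez adduct, zwitterion) | CN(C)[P+](N(C)C)(N(C)C)Oc1c([O-])n(C)c2cc(Br)c(Br)cc12 | intermediate (not isolated)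
7 | ({5,6-dibromo-3-[(dimethylamino)methyl]-1-methyl-2-oxoindolin-3-yl}oxy)tris(dimethylamino)phosphonium iodide (racemic) | CN(C)CC1(O[P+](N(C)C)(N(C)C)N(C)C)C(=O)N(C)c2cc(Br)c(Br)cc12.[I-] | intermediate (not isolated)
8 | (E)-5,6-dibromo-3-[(dimethylamino)methylidene]-1-methylindolin-2-one (E drawn; any Z isomer converges) | CN(C)/C=C1/C(=O)N(C)c2cc(Br)c(Br)cc12 | intermediate
9 | N-methyl-N-[(2,5,6-tribromo-1-methyl-1H-indol-3-yl)methylidene]methanaminium dibromophosphate | C[N+](C)=Cc1c(Br)n(C)c2cc(Br)c(Br)cc12.[O-]P(=O)(Br)Br | intermediate (not isolated)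
10 | 2,5,6-tribromo-1-methylgramine | CN(C)Cc1c(Br)n(C)c2cc(Br)c(Br)cc12 | target

## Step count and risks

Total step count: 4. Longest linear sequence: 4 (1 → 2 → 3 → 8 → 10).

Steps most likely to fail, in order of risk:

**Step 3 (key coupling).** The phosphonium enolate 6 may dimerise reductively with unreacted 3 (isoindigo or epoxide), free phosphine may be captured by the iminium salt, or 7 may hydrolyse or rearrange instead of eliminating. The fallback sets out from 3 and returns at 8, keeping the reversed-polarity logic but inverting the roles of the partners. (Dimethylaminomethyl)lithium F1 is made in the flask from tributyl[(dimethylamino)methyl]stannane and n-BuLi (THF, −78 °C, tin–lithium exchange) and added to the very electrophilic C3 ketone of 3 at −78 °C, where 1,2-addition should outrun bromine–lithium exchange. Water quench gives the tertiary carbinol 5,6-dibromo-3-[(dimethylamino)methyl]-3-hydroxy-1-methylindolin-2-one F2 (racemic). Dehydration of F2 with Martin sulfurane (CH2Cl2, rt), whose only β-hydrogens are on the CH2N carbon, gives 8.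

**Step 4 (bromodeoxygenation and reduction in one pot).** Hydride may attack C2 of the vinylogous amidinium 9 and remove the C2 bromine, or excess POBr3 may interfere with the borohydride. The fallback sets out from 8 and returns at 10. After the POBr3 stage the mixture is quenched with aq. NaOAc, so that 9 is hydrolysed to 2,5,6-tribromo-1-methylindole-3-carbaldehyde F3, which is isolated and purified. F3 is then submitted to reductive amination with Me2NH (2 M in THF), AcOH and NaBH(OAc)3 in ClCH2CH2Cl at rt; the iminium cation of 9 re-forms in the flask and is reduced by the milder, more selective hydride to give 10.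

**Step 2 (C5 bromination).** Some C7 bromination or over-bromination could give mixtures that are hard to separate. The fallback sets out from 2 and returns at 3, replacing direct bromination by nitration, reduction and a Sandmeyer reaction. Nitration of 2 (KNO3, conc. H2SO4, 0 °C) is reliably para to nitrogen and stops at mono-substitution, giving 6-bromo-1-methyl-5-nitroisatin F4. Reduction (Fe powder, NH4Cl, EtOH/H2O, 70 °C) gives 5-amino-6-bromo-1-methylisatin F5. Diazotisation (NaNO2, aq. HBr, 0 °C) gives 6-bromo-1-methyl-2,3-dioxoindoline-5-diazonium bromide F6, which is decomposed with CuBr (aq. HBr, 60 °C) to give 3.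

## Further compounds

F1 | step 3 | (dimethylaminomethyl)lithium | [Li]CN(C)C
F2 | step 3 | 5,6-dibromo-3-[(dimethylamino)methyl]-3-hydroxy-1-methylindolin-2-one (racemic) | CN(C)CC1(O)C(=O)N(C)c2cc(Br)c(Br)cc12
F3 | step 4 | 2,5,6-tribromo-1-methylindole-3-carbaldehyde | O=Cc1c(Br)n(C)c2cc(Br)c(Br)cc12
F4 | step 2 | 6-bromo-1-methyl-5-nitroisatin | CN1C(=O)C(=O)c2cc([N+](=O)[O-])c(Br)cc21
F5 | step 2 | 5-amino-6-bromo-1-methylisatin | CN1C(=O)C(=O)c2cc(N)c(Br)cc21
F6 | step 2 | 6-bromo-1-methyl-2,3-dioxoindoline-5-diazonium bromide | CN1C(=O)C(=O)c2cc([N+]#N)c(Br)cc21.[Br-]
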